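**Retrosynthetic overview**
1. Target 19 ⇒ acyclic allenyl aldehyde / α-propanoyloxy ester 17. One base closes the tetronic acid (ring C, Dieckmann) and then the 2,4-disubstituted furan (ring B, enolate onto allene) in the same flask.
2. 17 ⇒ dimethyl acetal 12 + 1-(furan-3-yl)prop-2-yn-1-ol 14 (Saucy–Marbet propargyl Claisen); ring A is the purchased 3-furyl unit.
3. 12 ⇒ (Z)-alkenyl iodide 7 + methyl (R)-glycidate 8 + propanoyl chloride; the only stereocentre is bought.
4. 7 ⇒ geranyl acetate 1 (E-alkene bought): selective ozonolysis, (Z)-iodo-olefination, copper-catalysed Grignard coupling with the C3 acetal 5.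
5. Ring order: A (bought) → C and B together in the last step.

Assumption: 1, 5, 8, 13 and all reagents are catalogue chemicals; 17 is used as the mixture of C12/allene-axis diastereomers, because both elements disappear when ring B aromatises.

**Step 1**
Reactants: 1 geranyl acetate
Product: 3 (2E)-3-methyl-6-oxohex-2-en-1-yl acetate, via secondary ozonide 2 (not isolated)
Conditions: O3 (1.0 equiv, Sudan red end point), CH2Cl2, −78 °C; Me2S, −78 → 20 °C
Reagents that add atoms: ozone, [O-][O+]=O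
Why: Chemoselective ozonolysis (Criegee mechanism), because the distal trisubstituted alkene is more electron-rich than the one deactivated by the allylic acetate, so one equivalent of ozone cleaves only it and the 2E alkene is untouched.

**Step 2**
Reactants: 3 (2E)-3-methyl-6-oxohex-2-en-1-yl acetate
Product: 4 (2E,6Z)-7-iodo-3-methylocta-2,6-dien-1-yl acetate
Conditions: EtPPh3I, n-BuLi, THF, 20 °C; I2, −78 °C; NaN(SiMe3)2, −20 °C; then 3, −78 → −20 °C
Reagents that add atoms: ethyltriphenylphosphonium iodide, CC[P+](c1ccccc1)(c1ccccc1)c1ccccc1.[I-]; iodine, II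
Why: Stork–Zhao-type Wittig iodo-olefination with the non-stabilised α-iodoethylidene ylide goes through the cis-oxaphosphetane and gives the (Z)-2-iodoalkene (iodine cis to the chain), the geometry that later becomes the Z-trisubstituted alkene.

**Step 3**
Reactants: 4 (2E,6Z)-7-iodo-3-methylocta-2,6-dien-1-yl acetate; 5 3-bromo-1,1-dimethoxypropane
Product: 7 (2Z,6E)-2-iodo-11,11-dimethoxy-6-methylundeca-2,6-diene, via Grignard reagent 6 (not isolated)
Conditions: 5, Mg, THF, ≤20 °C; then 4, Li2CuCl4 (3 mol %), THF, −20 → 0 °C; H2O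
Reagents that add atoms: none
Why: Copper-catalysed α-selective (SN2) allylic substitution of a primary allylic acetate by an alkyl Grignard reagent (Kochi/Fouquet–Schlosser-type coupling) keeps the E alkene and does not touch the alkenyl iodide at this temperature.

**Step 4**
Reactants: 7 (2Z,6E)-2-iodo-11,11-dimethoxy-6-methylundeca-2,6-diene; 8 methyl (2R)-oxirane-2-carboxylate
Product: 12 methyl (2R,4Z,8E)-13,13-dimethoxy-4,8-dimethyl-2-(propanoyloxy)trideca-4,8-dienoate, via alkenyllithium 9 (not isolated), via alkenylmagnesium bromide 10 (not isolated), via magnesium alkoxide 11 (not isolated)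
Conditions: t-BuLi (2.1 equiv), Et2O, −78 °C; MgBr2·OEt2, −78 → −40 °C; CuI (10 mol %), 8, THF, −40 °C; EtCOCl, −40 → 0 °C
Reagents that add atoms: propanoyl chloride, CCC(Cl)=O
Why: Iodine–lithium exchange and transmetalation proceed with retention of alkene geometry, the copper-catalysed epoxide opening occurs at the CH2 terminus of the glycidate so the (R) centre is carried over unchanged from 8, and the alkoxide is O-acylated in the same flask.

**Step 5**
Reactants: 13 furan-3-carbaldehyde
Product: 14 1-(furan-3-yl)prop-2-yn-1-ol (racemic)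
Conditions: HC≡CMgBr, THF, 0 °C; H2O
Reagents that add atoms: ethynylmagnesium bromide, C#C[Mg]Br
Why: Grignard 1,2-addition of an alkynyl nucleophile to an aldehyde; the carbinol centre is racemic and is destroyed in step 6.

**Step 6**
Reactants: 12 methyl (2R,4Z,8E)-13,13-dimethoxy-4,8-dimethyl-2-(propanoyloxy)trideca-4,8-dienoate; 14 1-(furan-3-yl)prop-2-yn-1-ol
Product: 17 methyl (2R,4Z,8E)-12-formyl-15-(furan-3-yl)-4,8-dimethyl-2-(propanoyloxy)pentadeca-4,8,13,14-tetraenoate, via mixed acetal 15 (not isolated), via propargyl enol ether 16 (not isolated)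
Conditions: 14 (3 equiv), EtCO2H (10 mol %), xylene, 135 °C, MeOH distilled off; used at once
Reagents that add atoms: none
Why: Saucy–Marbet reaction, in which acetal exchange and loss of methanol give the propargyl enol ether and its propargyl Claisen ([3,3]) rearrangement forms the C12–C13 bond and the β-allenic aldehyde regiospecifically; C12 and the allene axis form unselectively and are erased in step 7, C2 is untouched.

**Step 7**
Reactants: 17 methyl (2R,4Z,8E)-12-formyl-15-(furan-3-yl)-4,8-dimethyl-2-(propanoyloxy)pentadeca-4,8,13,14-tetraenoate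
Product: 19 (5R)-4-hydroxy-3-methyl-5-[(2Z,6E)-9-{5-[(furan-3-yl)methyl]furan-3-yl}-2,6-dimethylnona-2,6-dien-1-yl]furan-2(5H)-one, via potassium tetronate 18 (not isolated)
Conditions: KN(SiMe3)2 (3.5 equiv), THF (0.01 M), −78 °C then 25 °C; 1 M HCl to pH 3, 0 °C
Reagents that add atoms: none
Why: Proposed new method: the base forms the propanoate enolate, which closes the tetronic acid at −78 °C by Dieckmann condensation (the resulting tetronate protects C5–H, so the R centre is kept), and the same base turns the allenyl aldehyde into its extended enolate, whose oxygen adds to the central allene carbon on warming to give the aromatic furan after the bis(furyl)methyl anion is protonated by HN(SiMe3)2; the closest known reactions are the LiN(SiMe3)2 Dieckmann synthesis of tetronic acids and the KOt-Bu cycloisomerisation of 4-pentynones and allenyl carbonyl compounds to furans.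

**Compound list**
1 | geranyl acetate, (2E)-3,7-dimethylocta-2,6-dien-1-yl acetate | CC(C)=CCC/C(C)=C/COC(C)=O | starting material
2 | (2E)-5-(5,5-dimethyl-1,2,4-trioxolan-3-yl)-3-methylpent-2-en-1-yl acetate (secondary ozonide) | CC1(C)OOC(CC/C(C)=C/COC(C)=O)O1 | intermediate
3 | (2E)-3-methyl-6-oxohex-2-en-1-yl acetate | O=CCC/C(C)=C/COC(C)=O | intermediate
4 | (2E,6Z)-7-iodo-3-methylocta-2,6-dien-1-yl acetate | I/C(C)=C\CC/C(C)=C/COC(C)=O | intermediate
5 | 3-bromo-1,1-dimethoxypropane | COC(CCBr)OC | starting material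
6 | bromo(3,3-dimethoxypropyl)magnesium | COC(CC[Mg]Br)OC | intermediate
7 | (2Z,6E)-2-iodo-11,11-dimethoxy-6-methylundeca-2,6-diene | I/C(C)=C\CC/C(C)=C/CCCC(OC)OC | intermediate
8 | methyl (2R)-oxirane-2-carboxylate, methyl (R)-glycidate | COC(=O)[C@H]1CO1 | starting material
9 | [(2E,6E)-11,11-dimethoxy-6-methylundeca-2,6-dien-2-yl]lithium (Li cis to C4, geometry of 7 retained) | [Li]/C(C)=C\CC/C(C)=C/CCCC(OC)OC | intermediate
10 | bromo[(2Z,6E)-11,11-dimethoxy-6-methylundeca-2,6-dien-2-yl]magnesium | Br[Mg]/C(C)=C\CC/C(C)=C/CCCC(OC)OC | intermediate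
11 | bromomagnesium alkoxide of methyl (2R,4Z,8E)-2-hydroxy-13,13-dimethoxy-4,8-dimethyltrideca-4,8-dienoate | COC(=O)[C@@H](C/C(C)=C\CC/C(C)=C/CCCC(OC)OC)O[Mg]Br | intermediate
12 | methyl (2R,4Z,8E)-13,13-dimethoxy-4,8-dimethyl-2-(propanoyloxy)trideca-4,8-dienoate | COC(=O)[C@@H](C/C(C)=C\CC/C(C)=C/CCCC(OC)OC)OC(=O)CC | intermediate
13 | furan-3-carbaldehyde | O=Cc1ccoc1 | starting material
14 | 1-(furan-3-yl)prop-2-yn-1-ol (racemic) | OC(C#C)c1ccoc1 | intermediate
15 | methyl (2R,4Z,8E)-13-{[1-(furan-3-yl)prop-2-yn-1-yl]oxy}-13-methoxy-4,8-dimethyl-2-(propanoyloxy)trideca-4,8-dienoate | COC(=O)[C@@H](C/C(C)=C\CC/C(C)=C/CCCC(OC)OC(C#C)c1ccoc1)OC(=O)CC | intermediate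
16 | methyl (2R,4Z,8E)-13-{[1-(furan-3-yl)prop-2-yn-1-yl]oxy}-4,8-dimethyl-2-(propanoyloxy)trideca-4,8,12-trienoate | COC(=O)[C@@H](C/C(C)=C\CC/C(C)=C/CCC=COC(C#C)c1ccoc1)OC(=O)CC | intermediate
17 | methyl (2R,4Z,8E)-12-formyl-15-(furan-3-yl)-4,8-dimethyl-2-(propanoyloxy)pentadeca-4,8,13,14-tetraenoate (mixture at C12 and allene axis) | COC(=O)[C@@H](C/C(C)=C\CC/C(C)=C/CCC(C=O)C=C=Cc1ccoc1)OC(=O)CC | intermediate
18 | potassium salt of (5R)-5-[(2Z,6E)-10-formyl-13-(furan-3-yl)-2,6-dimethyltrideca-2,6,11,12-tetraen-1-yl]-4-hydroxy-3-methylfuran-2(5H)-one | CC1=C([O-])[C@@H](C/C(C)=C\CC/C(C)=C/CCC(C=O)C=C=Cc2ccoc2)OC1=O.[K+] | intermediate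
19 | (5R)-4-hydroxy-3-methyl-5-[(2Z,6E)-9-{5-[(furan-3-yl)methyl]furan-3-yl}-2,6-dimethylnona-2,6-dien-1-yl]furan-2(5H)-one | CC1=C(O)[C@@H](C/C(C)=C\CC/C(C)=C/CCc2coc(Cc3ccoc3)c2)OC1=O | target

**Totals**
Total step count: 7. Longest linear sequence: 6 steps (steps 1, 2, 3, 4, 6, 7); step 5 is a one-step side branch.

**Steps most likely to fail and fallbacks**

Step 7 (the double ring closure; the competing path is protonation of the extended enolate to a conjugated dienal). The fallback sets out from 17 and comes back at 19, closing the two rings separately by different chemistry. LiN(SiMe3)2 (2.2 equiv) in THF at −78 °C for 20 min with a cold AcOH quench performs only the Dieckmann condensation and gives (5R)-5-[(2Z,6E)-10-formyl-13-(furan-3-yl)-2,6-dimethyltrideca-2,6,11,12-tetraen-1-yl]-4-hydroxy-3-methylfuran-2(5H)-one F7. AgNO3 (10 mol %) in acetone at 20 °C (or AuCl3, 1 mol %, MeCN) then cycloisomerises the allenyl aldehyde of F7 to ring B, giving 19.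

Step 6 (acid and heat may isomerise the β-allenic aldehyde to the dienal, or degrade 14). The fallback sets out from 12 and comes back at 19, building ring B from a 1,4-dicarbonyl compound instead of an allene. Pyridinium tosylate in acetone/H2O unmasks the aldehyde, methyl (2R,4Z,8E)-4,8-dimethyl-13-oxo-2-(propanoyloxy)trideca-4,8-dienoate F4. Its pyrrolidine enamine is C-alkylated with 1-bromo-3-(furan-3-yl)propan-2-one and hydrolysed to methyl (2R,4Z,8E)-12-formyl-15-(furan-3-yl)-4,8-dimethyl-14-oxo-2-(propanoyloxy)pentadeca-4,8-dienoate F5. TsOH (cat.) in toluene effects Paal–Knorr closure to methyl (2R,4Z,8E)-11-{5-[(furan-3-yl)methyl]furan-3-yl}-4,8-dimethyl-2-(propanoyloxy)undeca-4,8-dienoate F6. LiN(SiMe3)2 in THF at −78 °C then gives 19 by Dieckmann condensation.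

Step 4 (three organometallic stages and an acylation in one flask, with an ester-bearing epoxide). The fallback sets out from 7 and comes back at 12, using an epoxide without an ester and adjusting the oxidation state afterwards. The alkenylmagnesium bromide 10 made as in step 4 opens the lithium alkoxide of (S)-glycidol (CuI cat., THF, −30 °C) to give (2R,4Z,8E)-13,13-dimethoxy-4,8-dimethyltrideca-4,8-diene-1,2-diol F1. TEMPO (cat.)/NaOCl (cat.)/NaClO2 at pH 6.7 oxidises only the primary alcohol to (2R,4Z,8E)-2-hydroxy-13,13-dimethoxy-4,8-dimethyltrideca-4,8-dienoic acid F2. Me3SiCHN2 in MeOH/toluene gives methyl (2R,4Z,8E)-2-hydroxy-13,13-dimethoxy-4,8-dimethyltrideca-4,8-dienoate F3, and EtCOCl/pyridine gives 12.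

**Further compounds**
F1 | step 4 | (2R,4Z,8E)-13,13-dimethoxy-4,8-dimethyltrideca-4,8-diene-1,2-diol | OC[C@@H](C/C(C)=C\CC/C(C)=C/CCCC(OC)OC)O
F2 | step 4 | (2R,4Z,8E)-2-hydroxy-13,13-dimethoxy-4,8-dimethyltrideca-4,8-dienoic acid | OC(=O)[C@@H](C/C(C)=C\CC/C(C)=C/CCCC(OC)OC)O
F3 | step 4 | methyl (2R,4Z,8E)-2-hydroxy-13,13-dimethoxy-4,8-dimethyltrideca-4,8-dienoate | COC(=O)[C@@H](C/C(C)=C\CC/C(C)=C/CCCC(OC)OC)O
F4 | step 6 | methyl (2R,4Z,8E)-4,8-dimethyl-13-oxo-2-(propanoyloxy)trideca-4,8-dienoate | COC(=O)[C@@H](C/C(C)=C\CC/C(C)=C/CCCC=O)OC(=O)CC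
F5 | step 6 | methyl (2R,4Z,8E)-12-formyl-15-(furan-3-yl)-4,8-dimethyl-14-oxo-2-(propanoyloxy)pentadeca-4,8-dienoate | COC(=O)[C@@H](C/C(C)=C\CC/C(C)=C/CCC(C=O)CC(=O)Cc1ccoc1)OC(=O)CC
F6 | step 6 | methyl (2R,4Z,8E)-11-{5-[(furan-3-yl)methyl]furan-3-yl}-4,8-dimethyl-2-(propanoyloxy)undeca-4,8-dienoate | COC(=O)[C@@H](C/C(C)=C\CC/C(C)=C/CCc1coc(Cc2ccoc2)c1)OC(=O)CC
F7 | step 7 | (5R)-5-[(2Z,6E)-10-formyl-13-(furan-3-yl)-2,6-dimethyltrideca-2,6,11,12-tetraen-1-yl]-4-hydroxy-3-methylfuran-2(5H)-one | CC1=C(O)[C@@H](C/C(C)=C\CC/C(C)=C/CCC(C=O)C=C=Cc2ccoc2)OC1=O
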